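Late in the earlier runs the starting material stands flat: at 3.00 min green holds 90.2%, amber 96.9% and red 90.0%. The missing parts track the ratios 10.0%, 2.50% and 10.0% of protic impurity to starting material charged, and red's plateau stands by 0.833 min, earlier than the asked time.

| flask | starting material | reagent | base | scavenger | protic impurity | remark | time |
|---|---|---|---|---|---|---|---|
| green | 0.11 M | 0.70 equiv | 0.10 equiv | 1.5 equiv | 0.011 M | run made earlier |  |
| amber | 0.44 M | 0.70 equiv | 0.10 equiv | 1.5 equiv | 0.011 M | run made earlier |  |
| red | 0.22 M | 0.70 equiv | 0.10 equiv | 1.5 equiv | 0.022 M | run made earlier |  |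
| flask | 0.22 M | 0.700 equiv | 0.100 equiv | 1.50 equiv | 0.0110 M |  | 4.0 min |

| run | time / min | starting material / % | product / % |
|---|---|---|---|
| green | 0.667 | 90.6 | 0.7 |
| green | 1.33 | 89.0 | 0.4 |
| green | 2.00 | 89.2 | 0.5 |
| green | 2.50 | 90.0 | 0.5 |
| green | 3.00 | 90.2 | 0.6 |
| amber | 0.667 | 97.4 | 0.2 |
| amber | 1.33 | 97.4 | 1.1 |
| amber | 2.00 | 95.7 | 0.7 |
| amber | 2.50 | 96.4 | 0.9 |
| amber | 3.00 | 96.9 | 1.8 |
| red | 0.250 | 92.1 | 0.4 |
| red | 0.500 | 90.6 | 0 |
| red | 0.833 | 89.9 | 0.3 |
| red | 1.50 | 90.3 | 0 |
| red | 3.00 | 90.0 | 0.7 |

(readings scatter by 0.5 percentage points)

- what is said of released group includes idle adduct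
- what may be going on: starting material + reagent + released group -> product + 2 released group; starting material + protic impurity -> quenched substrate; reagent + released group <-> idle adduct; base + released group <-> salt; scavenger + released group -> scavenged by-product; starting material + reagent -> product + released group
- the earlier runs do not show how much of reagent is bound; that part of a forecast is a guess

- part of the starting material that has reacted at 4.0 min
- share of the unused reagent that is free and not bound as idle adduct, at 4.0 min

For the new flask, the protic impurity charged divided by the starting material charged, the quench share, is 5.00%; it is the end state of the fast step, with protic impurity as its limiting reagent. Product then creeps: red reads 0.7% at 3.00 min, with a scatter of 0.5 percentage points, which scales to about 0.933% by 4.0 min. My reckoning for c is therefore 5.93%. Each product frees one released group, so on that estimate of the creep the free share of the unused reagent stands no lower than about 98.6%, an estimated floor and not a value.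

The forecast gave 6% and 99.5%, holding that “the impurity quenches it fast and stoichiometrically”. The flask gives 6.01% and 99.3%.

    starting material + reagent + released group → product + 2 released group (k = 3.80 M⁻² s⁻¹)
    starting material + protic impurity → quenched substrate (k = 0.570 M⁻¹ s⁻¹)
    reagent + released group ⇌ idle adduct, settled at all times (K = 640 M⁻¹)
    base + released group ⇌ salt, settled at all times (K = 1500 M⁻¹)
    scavenger + released group → scavenged by-product (k = 1.90 M⁻¹ s⁻¹)
    starting material + reagent → product + released group (k = 2.70 × 10⁻⁴ M⁻¹ s⁻¹)

In the flask the half-life of protic impurity by the quench, 0.095 min at 0.0935 min, is far shorter than the half-life of starting material by the direct step, 4.7 h at 4.00 min, which is long against 4.0 min. At 4.00 min the flask holds 0% of its protic impurity, quenched substrate at 5.00%, matching the quench share 5.00%, and product at 1.01%. A neighbouring flask with 0.044 M of protic impurity has a quench share of 20.0%; there, at 4.00 min, quenched substrate stands at 20.0%, product at 0.850%, and reacted starting material at 20.8%.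

Readings and results are calculated on assumed constants; the scatter is artificial.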